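##Retrosynthetic overview

1. The benzene ring is made last: an Alder–Rickert sequence (Diels–Alder, then retro-Diels–Alder loss of ethylene) joins a chiral γ-hydroxy ynoate and 1,5-dimethoxycyclohexa-1,4-diene, and the lactone then closes on the carbinol.
2. The γ-hydroxy ynoate comes from a vinyl carbinol by bromination, double dehydrobromination and C-acylation with methyl chloroformate.
3. The vinyl carbinol comes from the Grignard reagent of a spiroketal alkyl chloride and (R)-epichlorohydrin; the chlorohydrin is homologated by a sulfonium ylide through its oxirane.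
4. The spiroketal chloride comes from acetone dimethylhydrazone as a three-carbon linchpin between (R)-propylene oxide and (R)-2-(5-chloropentyl)oxirane (two azaenolate openings, then hydrolysis and spiroketalisation); that oxirane comes from 4-chlorobutylmagnesium bromide and (R)-epichlorohydrin.
5. Ring order: oxirane, then both spiroketal rings in one operation, then the benzene ring by cycloaddition, then the γ-lactone. All three carbinol centres come from (R)-epichlorohydrin (used in two separate steps) and (R)-propylene oxide.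

Assumption: the spiro carbon of a 1,6-dioxaspiro[4.4]nonane is only weakly biased, so it is set by acid equilibration (about 1:1 with the 5-epimer). Every spiroketal compound is carried as this pair (names and SMILES show the epimer that leads to the target). The target is separated from its 5-epimer by preparative HPLC at the end, and the epimer is re-equilibrated (PPTS, CH2Cl2) and recycled.

## Route

Step 1
Reactants: 1 1-bromo-4-chlorobutane; 2 (R)-epichlorohydrin
Product: 5 (2R)-2-(5-chloropentyl)oxirane, via Grignard reagent 3 (not isolated), via dichloro alcohol 4 (not isolated)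
Conditions: Mg, THF, 25 °C; added to 2 (0.9 equiv), CuI (10 mol%), THF, −40 → 0 °C; then 5 M aq. NaOH, rt; distillation
Reagents that add atoms: none
Why: Magnesium inserts into the C–Br bond only, and copper-catalysed Grignard opening of the epichlorohydrin at the epoxide CH2 (SN2) followed by Williamson-type closure of the chlorohydrin never breaks the C–O bond of the stereocentre, so the new oxirane keeps the bought (R) configuration.

Step 2
Reactants: 5 (2R)-2-(5-chloropentyl)oxirane; 6 acetone N,N-dimethylhydrazone; 7 (R)-propylene oxide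
Product: 11 (2R,5S,7R)-2-(5-chloropentyl)-7-methyl-1,6-dioxaspiro[4.4]nonane, via hydroxy hydrazone 8 (not isolated), via diol hydrazone 9 (not isolated), via dihydroxy ketone 10 (not isolated)
Conditions: 6 (1.1 equiv), n-BuLi, THF, 0 °C; 7 (1.1 equiv), 0 °C → rt; n-BuLi, −78 → 0 °C; 5 (1.0 equiv), 0 °C, 3 h; sat. aq. (CO2H)2/Et2O, rt; PPTS (cat.), CH2Cl2
Reagents that add atoms: none
Why: Corey–Enders azaenolate alkylation, in which lithiated 6 opens 7 at CH2, the second lithiation takes the less substituted α′ methyl and opens the oxirane of 5 at CH2 (lithium-assisted epoxide opening outruns SN2 at the unactivated primary chloride in THF), and acid hydrolysis releases the γ,γ′-dihydroxy ketone that spiroketalises, carries C2 and C7 unchanged from the two epoxides and sets the spiro carbon under thermodynamic control.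

Step 3
Reactants: 11 (2R,5S,7R)-2-(5-chloropentyl)-7-methyl-1,6-dioxaspiro[4.4]nonane; 2 (R)-epichlorohydrin
Product: 16 (3R)-9-[(2R,5S,7R)-7-methyl-1,6-dioxaspiro[4.4]nonan-2-yl]non-1-en-3-ol, via Grignard reagent 12 (not isolated), via chlorohydrin 13 (not isolated), via epoxide 14 (not isolated), via sulfonium betaine 15 (not isolated)
Conditions: Mg, I2 (cat.), THF, reflux; 2 (1.2 equiv), CuI (10 mol%), THF, −40 → 0 °C; aq. NH4Cl, extraction; crude 13 added to Me3S+ I− (4.5 equiv)/n-BuLi (4.4 equiv), THF, −10 °C → rt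
Reagents that add atoms: trimethylsulfonium iodide, C[S+](C)C.[I-]
Why: The Grignard reagent of the primary chloride opens the epichlorohydrin at its epoxide CH2 under copper catalysis (SN2), and excess dimethylsulfonium methylide closes the chlorohydrin to the oxirane and homologates it by one carbon to the allylic alcohol (Corey–Chaykovsky-type opening at CH2, then ylide-mediated elimination of dimethyl sulfide), none of which breaks the C–O bond of the carbinol, so it stays (R).

Step 4
Reactants: 16 (3R)-9-[(2R,5S,7R)-7-methyl-1,6-dioxaspiro[4.4]nonan-2-yl]non-1-en-3-ol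
Product: 17 (3R)-1,2-dibromo-9-[(2R,5S,7R)-7-methyl-1,6-dioxaspiro[4.4]nonan-2-yl]nonan-3-ol
Conditions: Br2 (1.05 equiv), K2CO3, CH2Cl2, −78 °C
Reagents that add atoms: bromine, BrBr
Why: Electrophilic anti addition of bromine to the terminal alkene under buffered conditions spares the spiroketal, and the new CHBr centre (both epimers) is destroyed again in the next step.

Step 5
Reactants: 17 (3R)-1,2-dibromo-9-[(2R,5S,7R)-7-methyl-1,6-dioxaspiro[4.4]nonan-2-yl]nonan-3-ol
Product: 19 methyl (4R)-4-hydroxy-10-[(2R,5S,7R)-7-methyl-1,6-dioxaspiro[4.4]nonan-2-yl]dec-2-ynoate, via lithiated alkynol 18 (not isolated)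
Conditions: LDA (4.1 equiv), THF, −78 → 0 °C; then ClCO2Me (1.1 equiv), −78 °C; aq. NH4Cl
Reagents that add atoms: methyl chloroformate, COC(=O)Cl
Why: Base-induced double dehydrobromination (E2) gives the lithium acetylide of the propargylic alkoxide, whose carbon is acylated by the chloroformate faster than the aggregated alkoxide oxygen, and the carbinol C–O bond is never broken, so C4 stays (R).

Step 6
Reactants: 19 methyl (4R)-4-hydroxy-10-[(2R,5S,7R)-7-methyl-1,6-dioxaspiro[4.4]nonan-2-yl]dec-2-ynoate; 20 1,5-dimethoxycyclohexa-1,4-diene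
Product: 24 (3R)-5,7-dimethoxy-3-{6-[(2R,5S,7R)-7-methyl-1,6-dioxaspiro[4.4]nonan-2-yl]hexyl}-2-benzofuran-1(3H)-one, via conjugated diene 21 (not isolated), via bicyclooctadiene adduct 22 (not isolated), via hydroxy ester 23 (not isolated)
Conditions: 20 (5 equiv), BHT (cat.), neat, 185 °C, sealed tube, 18 h; then PPTS (cat.), PhMe, 80 °C; prep. HPLC
Reagents that add atoms: none
Why: In this Alder–Rickert sequence the 1,4-diene conjugates in situ, the nucleophilic C4 terminus of the 1,3-diene bonds to the ynoate β-carbon in a regioselective Diels–Alder reaction, retro-Diels–Alder loss of ethylene forms the benzene ring with the ester between OMe and the carbinol side chain, and lactonisation closes the phthalide without touching any bond at C3, which stays (R).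

## Compound list

1 | 1-bromo-4-chlorobutane | ClCCCCBr | starting material
2 | (R)-epichlorohydrin, (2R)-2-(chloromethyl)oxirane | ClC[C@H]1CO1 | starting material
3 | 4-chlorobutylmagnesium bromide | ClCCCC[Mg]Br | intermediate
4 | (2R)-1,7-dichloroheptan-2-ol (formed as its magnesium alkoxide) | ClC[C@H](O)CCCCCCl | intermediate
5 | (2R)-2-(5-chloropentyl)oxirane | ClCCCCC[C@@H]1CO1 | intermediate
6 | acetone N,N-dimethylhydrazone | CC(C)=NN(C)C | starting material
7 | (R)-propylene oxide, (2R)-2-methyloxirane | C[C@@H]1CO1 | starting material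
8 | (2R)-5-(2,2-dimethylhydrazinylidene)hexan-2-ol (C=N geometry not fixed) | C[C@@H](O)CCC(C)=NN(C)C | intermediate
9 | (2R,8R)-13-chloro-5-(2,2-dimethylhydrazinylidene)tridecane-2,8-diol (C=N geometry not fixed) | ClCCCCC[C@@H](O)CCC(=NN(C)C)CC[C@@H](C)O | intermediate
10 | (2R,8R)-13-chloro-2,8-dihydroxytridecan-5-one | ClCCCCC[C@@H](O)CCC(=O)CC[C@@H](C)O | intermediate
11 | (2R,5S,7R)-2-(5-chloropentyl)-7-methyl-1,6-dioxaspiro[4.4]nonane | ClCCCCC[C@@H]1CC[C@]2(CC[C@@H](C)O2)O1 | intermediate
12 | {5-[(2R,5S,7R)-7-methyl-1,6-dioxaspiro[4.4]nonan-2-yl]pentyl}magnesium chloride | Cl[Mg]CCCCC[C@@H]1CC[C@]2(CC[C@@H](C)O2)O1 | intermediate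
13 | (2R)-1-chloro-8-[(2R,5S,7R)-7-methyl-1,6-dioxaspiro[4.4]nonan-2-yl]octan-2-ol | ClC[C@H](O)CCCCCC[C@@H]1CC[C@]2(CC[C@@H](C)O2)O1 | intermediate
14 | (2R,5S,7R)-7-methyl-2-{6-[(2R)-oxiran-2-yl]hexyl}-1,6-dioxaspiro[4.4]nonane | C1O[C@@H]1CCCCCC[C@@H]1CC[C@]2(CC[C@@H](C)O2)O1 | intermediate
15 | dimethyl{(3R)-3-oxido-9-[(2R,5S,7R)-7-methyl-1,6-dioxaspiro[4.4]nonan-2-yl]nonyl}sulfonium (betaine) | C[S+](C)CC[C@H]([O-])CCCCCC[C@@H]1CC[C@]2(CC[C@@H](C)O2)O1 | intermediate
16 | (3R)-9-[(2R,5S,7R)-7-methyl-1,6-dioxaspiro[4.4]nonan-2-yl]non-1-en-3-ol | C=C[C@H](O)CCCCCC[C@@H]1CC[C@]2(CC[C@@H](C)O2)O1 | intermediate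
17 | (3R)-1,2-dibromo-9-[(2R,5S,7R)-7-methyl-1,6-dioxaspiro[4.4]nonan-2-yl]nonan-3-ol (both C2 epimers) | BrCC(Br)[C@H](O)CCCCCC[C@@H]1CC[C@]2(CC[C@@H](C)O2)O1 | intermediate
18 | (3R)-9-[(2R,5S,7R)-7-methyl-1,6-dioxaspiro[4.4]nonan-2-yl]non-1-yn-3-ol (present as its dilithio salt) | C#C[C@H](O)CCCCCC[C@@H]1CC[C@]2(CC[C@@H](C)O2)O1 | intermediate
19 | methyl (4R)-4-hydroxy-10-[(2R,5S,7R)-7-methyl-1,6-dioxaspiro[4.4]nonan-2-yl]dec-2-ynoate | COC(=O)C#C[C@H](O)CCCCCC[C@@H]1CC[C@]2(CC[C@@H](C)O2)O1 | intermediate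
20 | 1,5-dimethoxycyclohexa-1,4-diene | COC1=CCC=C(OC)C1 | starting material
21 | 1,3-dimethoxycyclohexa-1,3-diene | COC1=CC(OC)=CCC1 | intermediate
22 | methyl 3-{(1R)-1-hydroxy-7-[(2R,5S,7R)-7-methyl-1,6-dioxaspiro[4.4]nonan-2-yl]heptyl}-1,5-dimethoxybicyclo[2.2.2]octa-2,5-diene-2-carboxylate (bridgehead configuration not fixed) | COC(=O)C1=C([C@H](O)CCCCCC[C@@H]3CC[C@]4(CC[C@@H](C)O4)O3)C2CCC1(OC)C=C2OC | intermediate
23 | methyl 2-{(1R)-1-hydroxy-7-[(2R,5S,7R)-7-methyl-1,6-dioxaspiro[4.4]nonan-2-yl]heptyl}-4,6-dimethoxybenzoate | COC(=O)c1c(OC)cc(OC)cc1[C@H](O)CCCCCC[C@@H]1CC[C@]2(CC[C@@H](C)O2)O1 | intermediate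
24 | (3R)-5,7-dimethoxy-3-{6-[(2R,5S,7R)-7-methyl-1,6-dioxaspiro[4.4]nonan-2-yl]hexyl}-2-benzofuran-1(3H)-one | COc1cc(OC)c2c(c1)[C@@H](CCCCCC[C@@H]1CC[C@]3(CC[C@@H](C)O3)O1)OC2=O | target

## Step count and weak points

Total step count: 6. Longest linear sequence: 6 steps (from 1 and 2 to 24).

The three steps most likely to fail:

Step 2. The second lithiation has to go to the α′ methyl in the presence of a lithium alkoxide, the azaenolate has to choose the oxirane over the primary chloride, and three components are joined in one flask. Fallback, setting out from 5 (with 7) and coming back at 11: the spiroketal is built by alkyne hydroalkoxylation instead of the hydrazone linchpin. Opening 7 with propargylmagnesium bromide (from propargyl bromide, Mg, cat. HgCl2, Et2O, −78 → 0 °C) gives (2R)-hex-5-yn-2-ol F1. TESCl and imidazole in CH2Cl2 give triethyl{[(2R)-hex-5-yn-2-yl]oxy}silane F2. Its lithium acetylide (n-BuLi, THF, −78 °C) with BF3·OEt2 opens 5 at the oxirane CH2, conditions under which a primary chloride is inert, to give (6R,12R)-1-chloro-12-[(triethylsilyl)oxy]tridec-8-yn-6-ol F3. AuCl (5 mol%) and PPTS in MeOH/CH2Cl2 then remove the silyl ether and add the C12 hydroxyl (5-exo) and the C6 hydroxyl (5-endo) to C9, the only alkyne carbon that can take both oxygens in five-membered rings, which gives 11 as the same equilibrium pair.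

Step 5. The acetylide has to be acylated in the presence of a lithium alkoxide and diisopropylamine. Fallback, setting out from 17 and coming back at 19: the elimination is stopped at the alkynol and the carboxyl carbon is brought in as CO2, which cannot cap the oxygen permanently. LDA (4.1 equiv, THF, −78 → 0 °C) and aqueous quench give 18, now isolated. n-BuLi (2.1 equiv, THF, −78 °C) and dry CO2 give, after mild acidification, (4R)-4-hydroxy-10-[(2R,5S,7R)-7-methyl-1,6-dioxaspiro[4.4]nonan-2-yl]dec-2-ynoic acid F4 (any O-carbonate reverts on work-up). TMSCHN2 in PhMe/MeOH at 0 °C gives 19.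

Step 6. A free γ-hydroxy ynoate is held at 185 °C, and the reaction relies on in situ conjugation of the 1,4-diene. Fallback, setting out from 19 and coming back at 24: the arene is built at lower temperature by a Diels–Alder/aromatisation with an acyclic ketene-acetal diene. Methyl (E)-3-methoxybut-2-enoate, LDA and TMSCl (THF, −78 °C) give (1E)-1,3-dimethoxy-1-(trimethylsilyloxy)buta-1,3-diene F5. F5 (3 equiv) and 19 in PhMe at 90–110 °C, then PPTS in wet THF at 60 °C, give directly (3R)-7-hydroxy-5-methoxy-3-{6-[(2R,5S,7R)-7-methyl-1,6-dioxaspiro[4.4]nonan-2-yl]hexyl}-2-benzofuran-1(3H)-one F6. The orientation is the same (diene CH2 terminus to the ynoate β-carbon), the cycloadduct aromatises by loss of methanol and trimethylsilanol, and the hydroxy ester lactonises. MeI, K2CO3, acetone, reflux methylates the chelated phenol to 24.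

Further compounds
F1 | step 2 | (2R)-hex-5-yn-2-ol | C[C@@H](O)CCC#C
F2 | step 2 | triethyl{[(2R)-hex-5-yn-2-yl]oxy}silane | C[C@@H](O[Si](CC)(CC)CC)CCC#C
F3 | step 2 | (6R,12R)-1-chloro-12-[(triethylsilyl)oxy]tridec-8-yn-6-ol | ClCCCCC[C@@H](O)CC#CCC[C@@H](C)O[Si](CC)(CC)CC
F4 | step 5 | (4R)-4-hydroxy-10-[(2R,5S,7R)-7-methyl-1,6-dioxaspiro[4.4]nonan-2-yl]dec-2-ynoic acid | OC(=O)C#C[C@H](O)CCCCCC[C@@H]1CC[C@]2(CC[C@@H](C)O2)O1
F5 | step 6 | (1E)-1,3-dimethoxy-1-(trimethylsilyloxy)buta-1,3-diene | C=C(OC)/C=C(/O[Si](C)(C)C)OC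
F6 | step 6 | (3R)-7-hydroxy-5-methoxy-3-{6-[(2R,5S,7R)-7-methyl-1,6-dioxaspiro[4.4]nonan-2-yl]hexyl}-2-benzofuran-1(3H)-one | COc1cc(O)c2c(c1)[C@@H](CCCCCC[C@@H]1CC[C@]3(CC[C@@H](C)O3)O1)OC2=O
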